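**Plan**
- Retrosynthesis: cut C12–C13 (B-alkyl Suzuki coupling with a Z-iodoenoate) and C11=C12 (methylenation); return C8–H and C6=C7 to a 7-en-6-one and its C6 silyl enol ether; cut C5–C10 and C8–C9 together (intramolecular Diels–Alder); then C7=C8 (aldol condensation) and C3–C4 (conjugate addition to mesityl oxide), ending at a six-carbon unit cut from geraniol.
- Enabling feature: the C6=C7 cyclohexene (ring B) is the adduct of a C5–C8 diene and a C9=C10 dienophile linked through C1–C4 of ring A; the C10 methyl and C11, cis on the ring, correspond to an E-configured 3-methyl-enoyl unit.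
- Forward: the chain C11–C9–C10–C1…C8–C17 is joined linearly; rings A and B then form together in one copper-catalysed cycloaddition; the C12–C16 side chain is joined last.
- Stereochemistry: the E-C9=C10 bond of geraniol fixes the C9/C10 relation; the (S,S)-t-Bu-box copper catalyst fixes their absolute configuration; the endo transition state gives the trans ring fusion at C5.
- C8 is set afterwards by suprafacial hydrogen delivery from an axial C6 diazene; the 13E alkene comes from anti hydroiodination of an ynoate and a stereoretentive coupling.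

Key step: step 12

Remark: labdane numbering is used (decalin C1–C10; side chain C11–C16 with C15 the acid carbon and C16 the acetoxymethyl carbon; C17 on C8; C20 the methyl on C10). The target is taken as the (5R,8S,9R,10S,13E) isomer encoded by its SMILES. TBS = tert-butyldimethylsilyl, PMB = 4-methoxybenzyl. Cycloadduct 20 is drawn as the endo product (C17 cis to C11); its C8 epimer, if a stepwise pathway forms it, would be carried on unchanged because C8 becomes trigonal in step 14.

**Step 1**
Reactants: 1 geraniol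
Product: 2 1-({[(2E)-3,7-dimethylocta-2,6-dien-1-yl]oxy}methyl)-4-methoxybenzene
Conditions: NaH, PMBCl, n-Bu4NI (cat.), THF/DMF, 0 °C → rt
Reagents that add atoms: 4-methoxybenzyl chloride, COc1ccc(CCl)cc1
Why: Williamson etherification masks the C11 hydroxyl as an ether that tolerates ozonolysis work-up, Grignard formation and amide base and can later be removed oxidatively in the presence of silyl ethers.

**Step 2**
Reactants: 2 geranyl PMB ether
Product: 4 (4E)-6-[(4-methoxybenzyl)oxy]-4-methylhex-4-en-1-ol, via truncated aldehyde 3 (not isolated)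
Conditions: O3, CH2Cl2/MeOH, −78 °C (Sudan Red 7B end point); then NaBH4, −78 → 0 °C
Reagents that add atoms: ozone, [O-][O+]=O
Why: Chemoselective ozonolysis of the more electron-rich remote alkene (the other is deactivated by the allylic ether), followed by borohydride reduction in the same flask, should give the six-carbon alcohol with the E-alkene intact.

**Step 3**
Reactants: 4 truncated alcohol
Product: 5 1-({[(2E)-6-bromo-3-methylhex-2-en-1-yl]oxy}methyl)-4-methoxybenzene
Conditions: CBr4, PPh3, CH2Cl2, 0 °C
Reagents that add atoms: carbon tetrabromide, BrC(Br)(Br)Br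
Why: Appel bromination converts the primary alcohol to the bromide under neutral conditions that leave the PMB ether and the trisubstituted alkene untouched.

**Step 4**
Reactants: 5 bromide; 6 mesityl oxide
Product: 8 (8E)-10-[(4-methoxybenzyl)oxy]-4,4,8-trimethyldec-8-en-2-one, via Grignard reagent 7 (not isolated)
Conditions: Mg, THF, 40 °C; CuBr·SMe2 (10 mol%), 6, THF, −40 → 0 °C; aq. NH4Cl
Reagents that add atoms: none
Why: Copper-catalysed conjugate addition of the primary Grignard reagent to the β,β-disubstituted enone forms C3–C4 and the quaternary C4 (no stereocentre), the copper catalyst suppressing 1,2-addition.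

**Step 5**
Reactants: 8 methyl ketone; 9 (tert-butyldimethylsilyloxy)acetaldehyde
Product: 10 (10E)-1-[(tert-butyldimethylsilyl)oxy]-2-hydroxy-12-[(4-methoxybenzyl)oxy]-6,6,10-trimethyldodec-10-en-4-one (racemic)
Conditions: LiN(i-Pr)2, THF, −78 °C; 9, −78 °C; AcOH
Reagents that add atoms: none
Why: Kinetic deprotonation occurs at the methyl group and not at the neopentyl C5 methylene, and the lithium enolate undergoes aldol addition to the aldehyde; the new carbinol centre is racemic and is removed in step 6.

**Step 6**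
Reactants: 10 aldol
Product: 12 (2E,10E)-1-[(tert-butyldimethylsilyl)oxy]-12-[(4-methoxybenzyl)oxy]-6,6,10-trimethyldodeca-2,10-dien-4-one, via β-mesylate 11 (not isolated)
Conditions: MsCl, Et3N, CH2Cl2, 0 °C → rt
Reagents that add atoms: none
Why: Mesylation of the β-hydroxy ketone and E1cB elimination by triethylamine should give the conjugated enone, the E-geometry of C7=C8 being the thermodynamic outcome.

**Step 7**
Reactants: 12 PMB-protected enone
Product: 13 (2E,10E)-1-[(tert-butyldimethylsilyl)oxy]-12-hydroxy-6,6,10-trimethyldodeca-2,10-dien-4-one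
Conditions: DDQ, CH2Cl2/pH 7 buffer, 0 °C → rt
Reagents that add atoms: none
Why: Oxidative PMB cleavage by DDQ (benzylic hydride abstraction, then hydrolysis) frees the allylic alcohol while the TBS ether, the enone and the alkenes persist; any enal from over-oxidation converges in step 8.

**Step 8**
Reactants: 13 allylic alcohol
Product: 14 (2E,10E)-12-[(tert-butyldimethylsilyl)oxy]-3,7,7-trimethyl-9-oxododeca-2,10-dienal
Conditions: TEMPO (10 mol%), PhI(OAc)2, CH2Cl2, rt
Reagents that add atoms: none
Why: TEMPO-catalysed oxidation takes the primary allylic alcohol to the enal without E/Z isomerisation and without touching the enone or the silyl ether.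

**Step 9**
Reactants: 14 enal
Product: 15 (2E,10E)-12-[(tert-butyldimethylsilyl)oxy]-3,7,7-trimethyl-9-oxododeca-2,10-dienoic acid
Conditions: NaClO2, NaH2PO4, 2-methylbut-2-ene, t-BuOH/H2O, rt
Reagents that add atoms: sodium chlorite, [Na+].[O-]Cl=O
Why: Pinnick oxidation converts the enal to the acid under buffered conditions that do not isomerise the C9=C10 bond, the alkene scavenger removing hypochlorite.

**Step 10**
Reactants: 15 acid; 16 2-oxazolidinone
Product: 18 3-[(2E,10E)-12-[(tert-butyldimethylsilyl)oxy]-3,7,7-trimethyl-9-oxododeca-2,10-dienoyl]-1,3-oxazolidin-2-one, via mixed pivalic anhydride 17 (not isolated)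
Conditions: t-BuCOCl, Et3N, THF, −20 °C; LiCl, 16, rt
Reagents that add atoms: none
Why: N-acylation of the oxazolidinone through the mixed anhydride with LiCl and Et3N avoids strong base, so the E-enoyl geometry and the enone should survive.

**Step 11**
Reactants: 18 keto imide
Product: 19 3-[(2E,8Z,10E)-9,12-bis[(tert-butyldimethylsilyl)oxy]-3,7,7-trimethyldodeca-2,8,10-trienoyl]-1,3-oxazolidin-2-one
Conditions: TBSOTf, Et3N, CH2Cl2, −78 → 0 °C
Reagents that add atoms: tert-butyldimethylsilyl trifluoromethanesulfonate, CC(C)(C)[Si](C)(C)OS(=O)(=O)C(F)(F)F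
Why: Soft enolisation silylates the ketone (far more reactive than the imide) at the α'-carbon C5 to give the cross-conjugated 2-silyloxydiene, the Z-enol ether being expected because the quaternary C4 avoids allylic strain with the C7 vinyl group.

**Step 12**
Reactants: 19 silyloxy tetraene imide
Product: 20 3-{[2-({[tert-butyl(dimethyl)silyl]oxy}methyl)-4-{[tert-butyl(dimethyl)silyl]oxy}-5,5,8a-trimethyl-1,2,4a,5,6,7,8,8a-octahydronaphthalen-1-yl]carbonyl}-1,3-oxazolidin-2-one (trans-fused; C10 methyl, C11 and C17 mutually cis; C5, C9 and C10 as in 36)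
Conditions: [Cu((S,S)-t-Bu-box)](SbF6)2 (15 mol%), 4 Å MS, CH2Cl2, −20 → 25 °C
Reagents that add atoms: none
Why: Proposed new method: the cationic square-planar chelate of the s-cis enoyl imide (divalent copper) lowers the dienophile LUMO while the 6-silyloxy group raises the diene HOMO and puts its largest coefficient on C5, so a strongly asynchronous [4+2] addition should forge the congested C5–C10 bond first (in the stepwise limit a Mukaiyama–Michael attack of C5 on C10 followed by Michael closure of C9 onto C8, which gives the same product); the closest known reaction type is the copper–bis(oxazoline)-catalysed intramolecular Diels–Alder reaction of trienyl N-acyloxazolidinones, not yet shown for a β,β-disubstituted dienophile or a neopentyl diene terminus. Ring B closes as the cyclohexene of the [4+2] event, suprafacial on both components (6-endo-trig at C8 in the stepwise limit), and ring A closes as the tether ring through the same C5–C10 bond (6-exo-trig with respect to the C9=C10 acceptor). The absolute configuration at C9 and C10 comes from the catalyst: a tert-butyl group of the (S,S)-ligand blocks the Si face of C9 in the chelate, so the diene adds to the Re face. The cis relation of the C10 methyl and C11 follows from the E-geometry of C9=C10, C5 is set trans to the C10 methyl by the endo transition state (imide carbonyl under the diene, chair-like C1–C4 tether), and C8 forms with C17 cis to C11 but is inconsequential because it becomes trigonal in step 14. The step needs enantioface, endo and periselectivity; these rest on two-point imide chelation, on the (8Z)-enol ether geometry that keeps the tether on the outside of the s-cis diene, and on intramolecularity, which should compensate for the low intrinsic reactivity of the trisubstituted dienophile.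

**Step 13**
Reactants: 20 cycloadduct
Product: 21 [2-({[tert-butyl(dimethyl)silyl]oxy}methyl)-4-{[tert-butyl(dimethyl)silyl]oxy}-5,5,8a-trimethyl-1,2,4a,5,6,7,8,8a-octahydronaphthalen-1-yl]methanol (stereocentres as in 20)
Conditions: LiBH4, MeOH (1 equiv), Et2O, 0 °C
Reagents that add atoms: none
Why: Borohydride reduction of the exocyclic imide carbonyl releases the oxazolidinone and gives the C11 alcohol without touching the silyl enol ether or any stereocentre.

**Step 14**
Reactants: 21 silyl enol ether alcohol
Product: 22 3-({[tert-butyl(dimethyl)silyl]oxy}methyl)-4-(hydroxymethyl)-4a,8,8-trimethyl-4a,5,6,7,8,8a-hexahydronaphthalen-1(4H)-one (C5, C9 and C10 as in 36)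
Conditions: Pd(OAc)2 (1.1 equiv), MeCN, rt
Reagents that add atoms: none
Why: Saegusa–Ito oxidation (silyl enol ether to a palladium enolate of divalent palladium, then β-hydride elimination of H8) should give the 7-en-6-one, making C8 trigonal so that both C8 epimers converge.

**Step 15**
Reactants: 22 enone
Product: 23 (E)-4-methylbenzenesulfonohydrazone of 22 at C6 (N–N bond anti to C5)
Conditions: TsNHNH2, AcOH (cat.), EtOH, 50 °C
Reagents that add atoms: 4-methylbenzenesulfonohydrazide, Cc1ccc(cc1)S(=O)(=O)NN
Why: Acid-catalysed condensation gives the α,β-unsaturated tosylhydrazone, the sulfonamide nitrogen pointing away from C5 and the C4 methyl groups.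

**Step 16**
Reactants: 23 tosylhydrazone
Product: 26 [2-({[tert-butyl(dimethyl)silyl]oxy}methyl)-5,5,8a-trimethyl-1,2,4a,5,6,7,8,8a-octahydronaphthalen-1-yl]methanol (C5, C8, C9 and C10 as in 36; C11 and C17 trans-diequatorial), via C6 tosylhydrazine 24 (not isolated), via allylic diazene 25 (not isolated)
Conditions: catecholborane, CHCl3, 0 °C; NaOAc·3H2O, 60 °C
Reagents that add atoms: none
Why: Reductive 1,3-transposition of an enone tosylhydrazone: hydride should add to C6 from the face opposite the axial C4 and C10 methyl groups, acetate-induced loss of sulfinate gives the axial allylic diazene, and its retro-ene loss of N2 delivers hydrogen suprafacially to the same face of C8, leaving C17 equatorial and the alkene at C6=C7.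

**Step 17**
Reactants: 26 alcohol
Product: 27 2-({[tert-butyl(dimethyl)silyl]oxy}methyl)-5,5,8a-trimethyl-1,2,4a,5,6,7,8,8a-octahydronaphthalene-1-carbaldehyde (stereocentres as in 26)
Conditions: DMP, pyridine, CH2Cl2, 0 °C → rt
Reagents that add atoms: none
Why: Dess–Martin oxidation gives the C11 aldehyde under non-epimerising conditions, the equatorial aldehyde also being the thermodynamic epimer at C9.

**Step 18**
Reactants: 27 aldehyde
Product: 28 tert-butyl{[1-ethenyl-5,5,8a-trimethyl-1,2,4a,5,6,7,8,8a-octahydronaphthalen-2-yl]methoxy}dimethylsilane (stereocentres as in 26)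
Conditions: Ph3PCH3Br, KOt-Bu, THF, 0 °C → rt
Reagents that add atoms: methyltriphenylphosphonium bromide, C[P+](c1ccccc1)(c1ccccc1)c1ccccc1.[Br-]
Why: Wittig methylenation with the non-stabilised ylide converts the hindered aldehyde into the C11=C12 vinyl group.

**Step 19**
Reactants: 29 methyl 4-hydroxybut-2-ynoate
Product: 30 methyl (2Z)-4-hydroxy-3-iodobut-2-enoate
Conditions: NaI, AcOH, MeCN, 80 °C
Reagents that add atoms: sodium iodide, [Na+].[I-]
Why: Conjugate hydroiodination of the ynoate (iodide adds to C3, protonation anti) gives the Z-β-iodoenoate with iodine cis to the ester, the geometry needed for C12 cis to C15.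

**Step 20**
Reactants: 28 vinyl decalin; 30 vinyl iodide
Product: 32 methyl (2E)-5-[2-({[tert-butyl(dimethyl)silyl]oxy}methyl)-5,5,8a-trimethyl-1,2,4a,5,6,7,8,8a-octahydronaphthalen-1-yl]-3-(hydroxymethyl)pent-2-enoate (ring stereocentres as in 36), via B-alkyl-9-BBN borane 31 (not isolated)
Conditions: 9-BBN, THF, rt; then 30, Pd(dppf)Cl2 (5 mol%), AsPh3 (10 mol%), aq. K3PO4, DMF, rt
Reagents that add atoms: none
Why: Anti-Markovnikov hydroboration of the monosubstituted alkene with 9-BBN (the hindered ring alkene is left alone) and B-alkyl Suzuki–Miyaura coupling form C12–C13 with retention of the iodoalkene geometry.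

**Step 21**
Reactants: 32 methyl ester
Product: 33 (2E)-5-[2-({[tert-butyl(dimethyl)silyl]oxy}methyl)-5,5,8a-trimethyl-1,2,4a,5,6,7,8,8a-octahydronaphthalen-1-yl]-3-(hydroxymethyl)pent-2-enoic acid
Conditions: LiOH, THF/MeOH/H2O, rt; 1 M HCl to pH 3
Reagents that add atoms: lithium hydroxide, [Li+].[OH-]
Why: Saponification frees the acid; the C16 hydroxyl is trans to the carboxyl group and cannot lactonise, and the primary TBS ether is stable to aqueous hydroxide.

**Step 22**
Reactants: 33 hydroxy acid
Product: 34 (2E)-3-[(acetyloxy)methyl]-5-[2-({[tert-butyl(dimethyl)silyl]oxy}methyl)-5,5,8a-trimethyl-1,2,4a,5,6,7,8,8a-octahydronaphthalen-1-yl]pent-2-enoic acid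
Conditions: Ac2O, pyridine, DMAP (cat.), CH2Cl2, 0 °C → rt; H2O
Reagents that add atoms: acetic anhydride, CC(=O)OC(C)=O
Why: DMAP-catalysed O-acylation esterifies the only free hydroxyl (C16), the carboxylic acid being recovered unchanged after the aqueous quench.

**Step 23**
Reactants: 34 silyl ether
Product: 35 (2E)-3-[(acetyloxy)methyl]-5-[2-(hydroxymethyl)-5,5,8a-trimethyl-1,2,4a,5,6,7,8,8a-octahydronaphthalen-1-yl]pent-2-enoic acid
Conditions: HF·pyridine, pyridine, THF, 0 °C → rt
Reagents that add atoms: none
Why: Buffered fluoride cleavage of the primary TBS ether leaves the acetate, the acid and both alkenes untouched.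

**Step 24**
Reactants: 35 hydroxy acid
Product: 36 CNP0217581.1, (2E)-3-[(acetyloxy)methyl]-5-[(1R,2S,4aR,8aS)-2-formyl-5,5,8a-trimethyl-1,2,4a,5,6,7,8,8a-octahydronaphthalen-1-yl]pent-2-enoic acid
Conditions: DMP, CH2Cl2, 0 °C
Reagents that add atoms: none
Why: Dess–Martin oxidation of the primary alcohol under neutral non-aqueous conditions should give the aldehyde without epimerisation at C8 or migration of the C6=C7 bond into conjugation.

**Compound list**
1 | geraniol, (2E)-3,7-dimethylocta-2,6-dien-1-ol | CC(C)=CCC/C(C)=C/CO | starting material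
2 | 1-({[(2E)-3,7-dimethylocta-2,6-dien-1-yl]oxy}methyl)-4-methoxybenzene | CC(C)=CCC/C(C)=C/COCc1ccc(OC)cc1 | intermediate
3 | (4E)-6-[(4-methoxybenzyl)oxy]-4-methylhex-4-enal (formed in the flask in step 2) | O=CCC/C(C)=C/COCc1ccc(OC)cc1 | intermediate
4 | (4E)-6-[(4-methoxybenzyl)oxy]-4-methylhex-4-en-1-ol | OCCC/C(C)=C/COCc1ccc(OC)cc1 | intermediate
5 | 1-({[(2E)-6-bromo-3-methylhex-2-en-1-yl]oxy}methyl)-4-methoxybenzene | BrCCC/C(C)=C/COCc1ccc(OC)cc1 | intermediate
6 | mesityl oxide, 4-methylpent-3-en-2-one | CC(C)=CC(C)=O | starting material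
7 | {(4E)-6-[(4-methoxybenzyl)oxy]-4-methylhex-4-en-1-yl}magnesium bromide (formed in the flask in step 4) | Br[Mg]CCC/C(C)=C/COCc1ccc(OC)cc1 | intermediate
8 | (8E)-10-[(4-methoxybenzyl)oxy]-4,4,8-trimethyldec-8-en-2-one | CC(=O)CC(C)(C)CCC/C(C)=C/COCc1ccc(OC)cc1 | intermediate
9 | (tert-butyldimethylsilyloxy)acetaldehyde | CC(C)(C)[Si](C)(C)OCC=O | starting material
10 | (10E)-1-[(tert-butyldimethylsilyl)oxy]-2-hydroxy-12-[(4-methoxybenzyl)oxy]-6,6,10-trimethyldodec-10-en-4-one (racemic at the carbinol carbon) | CC(C)(C)[Si](C)(C)OCC(O)CC(=O)CC(C)(C)CCC/C(C)=C/COCc1ccc(OC)cc1 | intermediate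
11 | methanesulfonate of 10 (formed in the flask in step 6; racemic) | CC(C)(C)[Si](C)(C)OCC(OS(C)(=O)=O)CC(=O)CC(C)(C)CCC/C(C)=C/COCc1ccc(OC)cc1 | intermediate
12 | (2E,10E)-1-[(tert-butyldimethylsilyl)oxy]-12-[(4-methoxybenzyl)oxy]-6,6,10-trimethyldodeca-2,10-dien-4-one | CC(C)(C)[Si](C)(C)OC/C=C/C(=O)CC(C)(C)CCC/C(C)=C/COCc1ccc(OC)cc1 | intermediate
13 | (2E,10E)-1-[(tert-butyldimethylsilyl)oxy]-12-hydroxy-6,6,10-trimethyldodeca-2,10-dien-4-one | CC(C)(C)[Si](C)(C)OC/C=C/C(=O)CC(C)(C)CCC/C(C)=C/CO | intermediate
14 | (2E,10E)-12-[(tert-butyldimethylsilyl)oxy]-3,7,7-trimethyl-9-oxododeca-2,10-dienal | CC(C)(C)[Si](C)(C)OC/C=C/C(=O)CC(C)(C)CCC/C(C)=C/C=O | intermediate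
15 | (2E,10E)-12-[(tert-butyldimethylsilyl)oxy]-3,7,7-trimethyl-9-oxododeca-2,10-dienoic acid | CC(C)(C)[Si](C)(C)OC/C=C/C(=O)CC(C)(C)CCC/C(C)=C/C(=O)O | intermediate
16 | 2-oxazolidinone | O=C1NCCO1 | starting material
17 | mixed anhydride of 15 with pivalic acid (formed in the flask in step 10) | CC(C)(C)[Si](C)(C)OC/C=C/C(=O)CC(C)(C)CCC/C(C)=C/C(=O)OC(=O)C(C)(C)C | intermediate
18 | 3-[(2E,10E)-12-[(tert-butyldimethylsilyl)oxy]-3,7,7-trimethyl-9-oxododeca-2,10-dienoyl]-1,3-oxazolidin-2-one | CC(C)(C)[Si](C)(C)OC/C=C/C(=O)CC(C)(C)CCC/C(C)=C/C(=O)N1CCOC1=O | intermediate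
19 | 3-[(2E,8Z,10E)-9,12-bis[(tert-butyldimethylsilyl)oxy]-3,7,7-trimethyldodeca-2,8,10-trienoyl]-1,3-oxazolidin-2-one (key-step precursor) | O=C1OCCN1C(=O)/C=C(\C)CCCC(C)(C)/C=C(O[Si](C)(C)C(C)(C)C)/C=C/CO[Si](C)(C)C(C)(C)C | intermediate
20 | trans-fused bicyclic C6 silyl enol ether imide (key-step product; C10 methyl, C11 and C17 cis; C5, C9, C10 as in 36) | O=C1OCCN1C(=O)[C@@H]1[C@H](CO[Si](C)(C)C(C)(C)C)C=C(O[Si](C)(C)C(C)(C)C)[C@@H]2C(C)(C)CCC[C@@]12C | intermediate
21 | C11 alcohol of the bicyclic silyl enol ether (stereocentres as in 20) | OC[C@@H]1[C@H](CO[Si](C)(C)C(C)(C)C)C=C(O[Si](C)(C)C(C)(C)C)[C@@H]2C(C)(C)CCC[C@@]12C | intermediate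
22 | 3-({[tert-butyl(dimethyl)silyl]oxy}methyl)-4-(hydroxymethyl)-4a,8,8-trimethyl-4a,5,6,7,8,8a-hexahydronaphthalen-1(4H)-one (7-en-6-one; C5, C9, C10 as in 36) | OC[C@@H]1C(CO[Si](C)(C)C(C)(C)C)=CC(=O)[C@@H]2C(C)(C)CCC[C@@]12C | intermediate
23 | (E)-tosylhydrazone of 22 at C6 | OC[C@@H]1C(CO[Si](C)(C)C(C)(C)C)=C/C(=N\NS(=O)(=O)c3ccc(C)cc3)[C@@H]2C(C)(C)CCC[C@@]12C | intermediate
24 | C6 tosylhydrazine from hydride addition to 23, nitrogen axial and syn to the C10 methyl (formed in the flask in step 16 as its catecholboryl derivative; drawn with free N–H and O–H) | OC[C@@H]1C(CO[Si](C)(C)C(C)(C)C)=C[C@H](NNS(=O)(=O)c3ccc(C)cc3)[C@@H]2C(C)(C)CCC[C@@]12C | intermediate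
25 | C6 allylic diazene (formed in the flask in step 16) | OC[C@@H]1C(CO[Si](C)(C)C(C)(C)C)=C[C@H](N=N)[C@@H]2C(C)(C)CCC[C@@]12C | intermediate
26 | [2-({[tert-butyl(dimethyl)silyl]oxy}methyl)-5,5,8a-trimethyl-1,2,4a,5,6,7,8,8a-octahydronaphthalen-1-yl]methanol (6-ene; C5, C8, C9, C10 as in 36) | OC[C@@H]1[C@@H](CO[Si](C)(C)C(C)(C)C)C=C[C@@H]2C(C)(C)CCC[C@@]12C | intermediate
27 | C11 aldehyde of 26 | O=C[C@@H]1[C@@H](CO[Si](C)(C)C(C)(C)C)C=C[C@@H]2C(C)(C)CCC[C@@]12C | intermediate
28 | C9 vinyl compound, tert-butyl{[1-ethenyl-5,5,8a-trimethyl-1,2,4a,5,6,7,8,8a-octahydronaphthalen-2-yl]methoxy}dimethylsilane | C=C[C@@H]1[C@@H](CO[Si](C)(C)C(C)(C)C)C=C[C@@H]2C(C)(C)CCC[C@@]12C | intermediate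
29 | methyl 4-hydroxybut-2-ynoate | COC(=O)C#CCO | starting material
30 | methyl (2Z)-4-hydroxy-3-iodobut-2-enoate | COC(=O)/C=C(/CO)I | intermediate
31 | 9-(C12-alkyl)-9-borabicyclo[3.3.1]nonane from 28 (formed in the flask in step 20) | C(C[C@@H]1[C@@H](CO[Si](C)(C)C(C)(C)C)C=C[C@@H]2C(C)(C)CCC[C@@]12C)B1C2CCCC1CCC2 | intermediate
32 | methyl (2E)-5-[2-({[tert-butyl(dimethyl)silyl]oxy}methyl)-5,5,8a-trimethyl-1,2,4a,5,6,7,8,8a-octahydronaphthalen-1-yl]-3-(hydroxymethyl)pent-2-enoate | COC(=O)/C=C(/CO)CC[C@@H]1[C@@H](CO[Si](C)(C)C(C)(C)C)C=C[C@@H]2C(C)(C)CCC[C@@]12C | intermediate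
33 | carboxylic acid of 32 | OC(=O)/C=C(/CO)CC[C@@H]1[C@@H](CO[Si](C)(C)C(C)(C)C)C=C[C@@H]2C(C)(C)CCC[C@@]12C | intermediate
34 | C16 acetate of 33 | CC(=O)OC/C(=C/C(=O)O)CC[C@@H]1[C@@H](CO[Si](C)(C)C(C)(C)C)C=C[C@@H]2C(C)(C)CCC[C@@]12C | intermediate
35 | C17 alcohol (desilylated 34) | CC(=O)OC/C(=C/C(=O)O)CC[C@@H]1[C@@H](CO)C=C[C@@H]2C(C)(C)CCC[C@@]12C | intermediate
36 | CNP0217581.1, (2E)-3-[(acetyloxy)methyl]-5-[(1R,2S,4aR,8aS)-2-formyl-5,5,8a-trimethyl-1,2,4a,5,6,7,8,8a-octahydronaphthalen-1-yl]pent-2-enoic acid | CC(=O)OC/C(=C/C(=O)O)CC[C@@H]1[C@@H](C=O)C=C[C@@H]2C(C)(C)CCC[C@@]12C | target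

**Step count and risks**
Total: 24 steps. Longest linear sequence: 23 steps (steps 1–18 and 20–24 from geraniol); step 19 is a one-step branch.

Steps most likely to fail:

1. Step 12 (proposed new method). The cycloaddition may stall or lose selectivity. Bond formation between the neopentyl C5 and the fully substituted C10 is slow, so protodesilylation of the dienol ether, an exo pathway (cis ring fusion) or arrest after the first Michael bond could overtake the catalysed endo path. The fallback uses known chemistry, an auxiliary-controlled, aluminium-promoted intramolecular Diels–Alder reaction of a chiral N-acyloxazolidinone. Acid 15 is coupled through anhydride 17 with (R)-4-benzyl-2-oxazolidinone (LiCl, Et3N) to give the chiral keto imide F1. TBSOTf/Et3N converts it into the chiral silyl dienol ether F2. Me2AlCl (1.4 equiv, CH2Cl2, −30 °C) forms the bidentate chelate in which the benzyl group shields the Si face of C9, so cyclisation should give the auxiliary-bearing cycloadduct F3 with the same configuration at C5, C9 and C10. LiBH4 cleavage of the auxiliary returns to alcohol 21.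

2. Step 15. Condensation at C6 may be slow or incomplete because the carbonyl is flanked by C5 and the C4 gem-dimethyl group, and forcing it with more acid or heat risks loss of the C17 silyl ether. The fallback assembles the sulfonylhydrazone in two stages from the much smaller and more nucleophilic hydrazine. Enone 22 and hydrazine hydrate (EtOH, rt to 50 °C) give the N-unsubstituted hydrazone F4; a pyrazoline cannot form because its C=N carbon would sit at a bridgehead. Selective N-sulfonylation with TsCl (1.0 equiv, pyridine, 0 °C; the hindered C11 hydroxyl should react more slowly than the hydrazone nitrogen) then gives tosylhydrazone 23.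

3. Step 14. β-Hydride elimination toward the fully substituted C8 may be slow, so protodesilylation to the saturated 6-ketone or palladium-mediated oxidation of the C11 alcohol could compete. The fallback replaces palladium by selenoxide elimination. Silyl enol ether 21 and PhSeCl (CH2Cl2, −78 °C) give the axial 7-phenylselanyl 6-ketone F5. Oxidation with H2O2/pyridine (0 °C) then triggers syn-elimination of the selenoxide with the cis H8 and gives enone 22.

**Further compounds**
F1 | step 12 | (4R)-4-benzyl-3-[(2E,10E)-12-[(tert-butyldimethylsilyl)oxy]-3,7,7-trimethyl-9-oxododeca-2,10-dienoyl]-1,3-oxazolidin-2-one | CC(C)(C)[Si](C)(C)OC/C=C/C(=O)CC(C)(C)CCC/C(C)=C/C(=O)N1[C@H](Cc2ccccc2)COC1=O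
F2 | step 12 | (4R)-4-benzyl-3-[(2E,8Z,10E)-9,12-bis[(tert-butyldimethylsilyl)oxy]-3,7,7-trimethyldodeca-2,8,10-trienoyl]-1,3-oxazolidin-2-one | CC(C)(C)[Si](C)(C)OC/C=C/C(O[Si](C)(C)C(C)(C)C)=C/C(C)(C)CCC/C(C)=C/C(=O)N1[C@H](Cc2ccccc2)COC1=O
F3 | step 12 | (4R)-4-benzyl-oxazolidinone analogue of cycloadduct 20 (ring stereocentres as in 20) | C(=O)([C@@H]1[C@H](CO[Si](C)(C)C(C)(C)C)C=C(O[Si](C)(C)C(C)(C)C)[C@@H]2C(C)(C)CCC[C@@]12C)N1[C@H](Cc2ccccc2)COC1=O
F4 | step 15 | N-unsubstituted (E)-hydrazone of enone 22 at C6 | OC[C@@H]1C(CO[Si](C)(C)C(C)(C)C)=C/C(=N\N)[C@@H]2C(C)(C)CCC[C@@]12C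
F5 | step 14 | 7-(phenylselanyl) 6-ketone from 21 (selenium axial and cis to H8) | OC[C@@H]1[C@H](CO[Si](C)(C)C(C)(C)C)[C@@H]([Se]c3ccccc3)C(=O)[C@@H]2C(C)(C)CCC[C@@]12C
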